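**Same charges.** The elm run holds the charges of alpha and its readings stop at 6.00 d, so alpha is elm left for 4.00 d more. At that last reading elm shows hardly any starting material, 0.1%, far less than its 12.1% target. Little new target can therefore appear in alpha after that time, and over-reaction goes on eroding what stands.

| setting | elm | birch | alpha | eta | beta |
|---|---|---|---|---|---|
| starting material | 10 mM | 20 mM | 10 mM | 10 mM | 10 mM (fed, over 8.0 d) |
| second substrate | 5 mM | 5 mM | 5.00 mM | 5.00 mM (fed, over 8.0 d) | 5.00 mM |
| enzyme | 0.53 µM | 0.53 µM | 0.53 µM | 0.53 µM | 0.53 µM |
| remark | run made earlier | run made earlier | everything together at the start | all else is in the flask from the start; the feed brings no volume worth counting | all else is in the flask from the start; the feed brings no volume worth counting |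
| time |  |  | 10 d | 10 d | 10 d |

elm run (percent of the starting material charged)

| time / d | target / % | starting material / % |
|---|---|---|
| 1.67 | 26.5 | 1.7 |
| 3.00 | 19.3 | 0.3 |
| 5.00 | 14.3 | 0.3 |
| 6.00 | 12.1 | 0.1 |

birch run (percent of the starting material charged)

| time / h | target / % | starting material / % |
|---|---|---|
| 6.00 | 13.7 | 20.1 |
| 12.0 | 17.7 | 9.0 |
| 20.0 | 19.1 | 4.2 |
| 25.0 | 18.8 | 2.3 |

(each reading ± 0.3 percentage points)

* the flask that comes out highest in amount of target, in percent of the starting material charged, or "all alike" when all lie within 1.5 percentage points (alpha / eta / beta / all alike)
* target at the end, in percent of the starting material charged, alpha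
* target at the end, in percent of the starting material charged, eta
* target at the end, in percent of the starting material charged, beta

- a species is counted by the starting material in it: one self-condensation product counts as two
- the numbers in the tables scatter with a standard deviation of 0.3 percentage points
- on the list of suspects stand: starting material + enzyme <-> complex A; complex A -> enzyme + target; second substrate + enzyme <-> complex B; complex B -> enzyme + second product; enzyme + target -> enzyme + over-reaction product; 2 starting material -> self-condensation product; 2 enzyme -> spent catalyst

**First pass.** On a steady enzyme, over-reaction is a pseudo-first-order fall of target, so I read its rate from elm between 3.00 d and 6.00 d: 0.156 /d. Carried on to 10 d, this puts alpha at 6.49%. But between 1.67 d and 3.00 d the same reading gives 0.238 /d, which is faster. The rate sinks as the days pass, as it should if enzyme pairs off into spent catalyst, so my first answer leans low.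

**Second pass.** I put that sinking rate back in by letting target fall by a fixed share for each fixed share of time gained. Elm gives 0.674, my fade exponent: the logarithm of the drop in target over the logarithm of the stretch in time. Run on from elm's last reading, it puts alpha at 8.58%, higher than the first pass and lower than elm's last reading. That is my figure. It assumes that target is no longer being made, so I give none for beta, whose starting material is fed over 8.0 d. Neither earlier run feeds second substrate, so I leave eta without a figure too.

**The result.** The forecast names beta as highest, with 7.5% for alpha, 8% for eta and 30% for beta, and reads the slowing decay as one that “suggests the enzyme is dying”; its alpha lies below mine. The flasks give 8.47% for alpha, 11.5% for eta and 31.6% for beta, so beta stands highest.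

    starting material + enzyme ⇌ complex A (K = 52.0 /M, k = 160 /M/s)
    complex A → enzyme + target (k = 1.90 /s)
    second substrate + enzyme ⇌ complex B (K = 190 /M, k = 240 /M/s)
    complex B → enzyme + second product (k = 0.240 /s)
    enzyme + target → enzyme + over-reaction product (k = 12.0 /M/s)
    2 starting material → self-condensation product (k = 0.00340 /M/s)
    2 enzyme → spent catalyst (k = 7.90 /M/s)

**Earlier reading.** Alpha's 8.47% stands beside my 8.58%. The neighbour is the same flask as alpha, read at 2.5 d instead of 10 d. I start from alpha's end value and walk back with the fade exponent 0.674 over that shortening of the time, by a factor of 4.00, which gives 21.6% target. Starting material in the neighbour stands at 0.49%, hardly any. The neighbour reads 21.8% target.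

The readings come from a simulation with made-up constants, and the scatter is random.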